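Moles per litre of X were the unit of my ledger, since percent of the J and Q charged hides what the reagent bought.

in all of them: D 0.10 mM
- autumn: J 0.10 M; Q 0.10 M; X 0.30 M; temperature 25 °C; the very flask that is asked about, followed so far
- winter: J 0.15 M; Q 0.15 M; X 0.30 M; temperature 31 °C; run made earlier
- flask: J 0.10 M; Q 0.10 M; X 0.300 M; temperature 25 °C; time 5.0 min

autumn run (percent of the J and Q together charged)

| time / min | L / % |
|---|---|
| 0.250 | 16 |
| 0.833 | 35 |
| 1.33 | 40 |
| 2.00 | 47 |
| 3.00 | 46 |

winter run (percent of the J and Q together charged)

| time / s | L / % |
|---|---|
| 10.0 | 17 |
| 15.0 | 20 |
| 30.0 | 31 |
| 60.0 | 38 |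

(readings scatter by 2 percentage points)

- X is single-handed; J and Q are mirror images of each other, charged as a racemate, each of them at the stated concentration
- removed L is counted in
- steps thought possible: X + J -> L; X + Q -> G; X -> E; 2 X -> Z; J + D <-> Q + D
- additions bring no volume worth counting
- the handed part of X does not stay in what it makes, so the products of the two hands are mirror images too

- west: at 5.0 min add D, 100% of the amount charged, then wait 1.5 min
- east: at 5.0 min add X, 100% of the amount charged, then wait 1.5 min
- north: at 5.0 min raise the temperature by 10 K, then wait 1.5 min
- north-west: change nothing and wait 1.5 min more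
- south: at 5.0 min take out 90% of the L then present, then wait 1.5 min

- L, in percent of the J and Q together first charged, at 5.0 min
- which option adds most L ("none" when 2 percentage points or less is all one gets) (west / east / north / north-west / south / none)
- L present, with what was taken out counted in, in percent of the J and Q together first charged, after west
- L present, with what was taken out counted in, in percent of the J and Q together first charged, after east

The first entry was L. The autumn reading at 2.00 min was 47%, which is 0.0940 M of L against 0.30 M of X charged. I called the moles of L made per mole of X charged the X yield, and here it read 31.3%. The winter run, at its last reading, gave 0.114 M of L, an X yield of 38.0%. That run was still slowing, gaining 7 percentage points in its last 30.0 s, with 12 points of J not yet turned into L even without any fed in from Q. So I took X as the limiting reagent.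

The second entry held the rest of the autumn X, 0.206 M, which that reading left unplaced among free X, G, E and Z. The last two autumn readings, 47% and 46%, lay within the scatter of 2 points of each other, so they could not tell a slow rise from a plateau, and I committed to about 46.5% at the asked time.

West, north, north-west and south add no X, so I chose east. I assumed that a dose earns the X yield scaled by the J it meets. Without racemisation, J stands at 0.00600 M, and the dose gains 2.8 points. If D keeps J and Q level, J is half of at most 0.106 M, and the gain is at most 25 points. The margin is 2 points, and the readings did not place the gain within that range.

The forecast also named east, with 47.5% now, 47.6% after west and 50.5% after east, holding that “Fresh X consumes most of the remaining J”.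

The flask gave 49.9% now, 50.3% after west and 66.1% after east, so east added 16 points.

    X + J → L (k = 0.110 L mol⁻¹ s⁻¹, Ea = 53.0 kJ mol⁻¹)
    X + Q → G (k = 0.0270 L mol⁻¹ s⁻¹, Ea = 48.0 kJ mol⁻¹)
    X → E (k = 0.00710 s⁻¹, Ea = 86.0 kJ mol⁻¹)
    2 X → Z (k = 0.0120 L mol⁻¹ s⁻¹, Ea = 45.0 kJ mol⁻¹)
    J + D ⇌ Q + D, rate k5*[D]*[J] forward; the back reaction follows from the equilibrium constant (k = 180 L mol⁻¹ s⁻¹, Ea = 40.0 kJ mol⁻¹)
    (constants at 25 °C)

In this flask the step from X to E used X 0.65 times as fast as the step from X + J to L at the start and 1.8 times as fast at 5.00 min, when 1.3% of the charged X and 35% of the charged J were left and the X yield stood at 33.2%. The neighbour charged with 0.075 M of X, with 0.40% of that X left at 5.00 min, held 17.8% of L, an X yield of 47.4%.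

The runs were generated by integration with constants of no real substance, noise included.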